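All runs were computed for an exercise; noise was put on by code.

In a one-step world the target climbs and stays, but the gamma run read 31% at 4.00 h and 18% at 25.0 h, so target was being used up as well as made. The flask asked about is delta carried on.

1. when, up to 2.5 d, the flask holds most target
2. the amount of target, in percent of the substrate charged, at that time

in all of them: gas phase 140 mM (held); catalyst 0.5 mol%
- delta: substrate 2 M; the very flask that is asked about, followed so far
- gamma: substrate 3 M; run made earlier
- flask: substrate 2.0 M; time 2.5 d

| run | time / h | target / % |
|---|---|---|
| delta | 0.500 | 11 |
| delta | 1.00 | 18 |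
| delta | 2.00 | 23 |
| delta | 4.00 | 28 |
| delta | 8.00 | 26 |
| gamma | 2.00 | 31 |
| gamma | 4.00 | 31 |
| gamma | 6.00 | 28 |
| gamma | 12.0 | 17 |
| gamma | 25.0 | 18 |

(each reading ± 2 percentage points)

Both runs had the same catalyst loading, so gamma held 1.50 times delta's catalyst concentration. I supposed that with the gas phase held each step was pseudo-first-order and ran in proportion to catalyst. Fractions of the charge should then follow one clock: hours multiplied by the run's substrate charge over 2 M.

I read the two tables against each other on that clock. Gamma's 2.00 h became 3.00 h with 31%, then came delta's 4.00 h with 28%, then gamma's 4.00 h at 6.00 h with 31%. Delta's 8.00 h gave 26%, and gamma's 6.00 h, at 9.00 h, gave 28%. With a scatter of 2 percentage points, these readings lie on one hump, so the hours to watch were those between 3.00 h and 6.00 h.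

I took the middle of that span, 0.188 d, as the peak clock time, and the mean of the three top readings, 30.0%, as its height.

The forecast gave 29% at 0.21 d, a time later than my peak clock time, holding that the gamma run “should run about 1.5 times faster, perhaps more”.

The flask gave 30.7% at 0.160 d, earlier than my peak clock time.

    target + catalyst ⇌ isomer of the product + catalyst, rate k1*[catalyst]*[target] forward; the back reaction follows from the equilibrium constant (K = 7.41, k = 0.00315 /M/s)
    substrate + dissolved gas + catalyst ⇌ catalyst + target (K = 4.53 /M, k = 0.0621 /M²/s)
    gas phase ⇌ dissolved gas, rate k3*(csat - [dissolved gas]) (kL = 0.0344 /s)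

The neighbouring flask had 0.50 M of substrate at the same loading, so I placed its peak at 0.750 d. Its end at 2.5 d then stood at 0.625 d on the clock, 3.33 times the peak clock time and past the top. It reached 30.8% at best. At its end it held 22.1% target, less than this flask's 29.4% at 0.250 d and more than this flask's 15.4% at 1.25 d.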